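Time works on the complex with one exchanged from both sides: the exchange makes it, and the flattening readings say that something also takes it away.

all flasks: starting complex 0.21 M
- epsilon: incoming ligand 0.12 M; run made earlier
- delta: incoming ligand 0.17 M; run made earlier
- alpha: incoming ligand 0.29 M; run made earlier
- Sunday's: incoming ligand 0.315 M; time 40 h
- Monday's: incoming ligand 0.105 M; time 40 h

| run | time / h | complex with one exchanged / % | complex with two exchanged / % |
|---|---|---|---|
| epsilon | 2.50 | 9.0 | 0.1 |
| epsilon | 8.00 | 19.0 | 0.4 |
| epsilon | 12.0 | 21.7 | 0.2 |
| epsilon | 20.0 | 23.9 | 0.9 |
| delta | 1.50 | 7.2 | 0.2 |
| delta | 4.00 | 17.8 | 0.3 |
| delta | 8.00 | 25.8 | 0.4 |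
| delta | 20.0 | 29.1 | 1.0 |
| alpha | 2.50 | 19.8 | 0.1 |
| alpha | 8.00 | 38.5 | 1.0 |
| alpha | 12.0 | 43.1 | 1.7 |
| alpha | 20.0 | 41.7 | 2.0 |

(readings scatter by 0.5 percentage points)

- which of these holds the largest part of the starting complex at the end of Sunday's (complex with two exchanged / complex with three exchanged / starting complex / complex with one exchanged)
- which of these holds the largest part of the starting complex at the end of Monday's (complex with two exchanged / complex with three exchanged / starting complex / complex with one exchanged)
- complex with one exchanged at the end of Sunday's, in percent of the starting complex charged

- in percentages every species weighs as the starting complex in it: one idle adduct counts as two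
- for complex with two exchanged the idle adduct is counted in
- steps thought possible: complex with one exchanged + incoming ligand <-> leaving ligand + complex with two exchanged; starting complex + incoming ligand <-> leaving ligand + complex with one exchanged; complex with two exchanged + incoming ligand <-> leaving ligand + complex with three exchanged; complex with one exchanged -> decomposed reagent; starting complex + complex with two exchanged <-> idle adduct
- in an amount of complex with two exchanged, one idle adduct counts as one complex with two exchanged

The complex with two exchanged reads at most 2.0% in the alpha run's last reading, so I count the first exchange as the step that uses ligand. Starting complex and incoming ligand then fall by equal molarity. The logarithm of ligand left over complex left, each as a part of its charge, climbs straight with time, with slope k times the ligand's excess over the complex, k being the rate constant of the first exchange. The alpha run's first reading gives k = 0.329 M⁻¹ h⁻¹.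

Between its last two readings, at 16.0 h, the alpha run holds 34.5% of its starting complex and 0.152 M ligand. What is made, less the change read, is what is lost. Divided by the mean amount, that gives 0.0449 h⁻¹, the share of complex with one exchanged lost per hour, which I call d.

The same reckoning on the epsilon run gives 0.0357 h⁻¹. The two part. With readings scattered by 0.5 percentage points, the change read is 33.8% of the loss in the epsilon run against 9.19% in the alpha run, so the epsilon figure leans harder on noise and I keep the alpha one.

On Sunday's the logarithm leaves 44.6%, 25.1% and 10.0% of the starting complex at a quarter, half and all of the time. Letting each exchanged part decay by d from the middle of its window, I expect 27.4% of complex with one exchanged, which leads. On Monday's the ligand is the limiting reagent and 57.2% of the starting complex stays, more than the 42.8% that reacted.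

The forecast says complex with one exchanged at 27% on Sunday's and starting complex on Monday's, holding that “The loss is not ligand-dependent, so it is decomposition rather than onward exchange”.

Sunday's gives complex with one exchanged at 26.1%, and Monday's gives starting complex at 56.7%.

    complex with one exchanged + incoming ligand ⇌ leaving ligand + complex with two exchanged (K = 4.01, k = 0.0168 M⁻¹ h⁻¹)
    starting complex + incoming ligand ⇌ leaving ligand + complex with one exchanged (K = 56.4, k = 0.353 M⁻¹ h⁻¹)
    complex with two exchanged + incoming ligand ⇌ leaving ligand + complex with three exchanged (K = 0.860, k = 0.697 M⁻¹ h⁻¹)
    complex with one exchanged → decomposed reagent (k = 0.0419 h⁻¹)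
    starting complex + complex with two exchanged ⇌ idle adduct, settled at all times (K = 2.53 M⁻¹)

At 6.51 h in Sunday's, the half-life of complex with one exchanged by decomposition is 17 h, shorter than the 190 h by the forward second exchange, and that second figure is long against 40 h. My d, read from the alpha run, times the mean amount from 20.0 h to 40.0 h reckons 31 points of decomposed reagent on Sunday's, where the flask gains 29 points, going from 31.0% to 59.8%. On Monday's the same reckoning gives 16 points, where the flask gains 15 points, going from 13.4% to 28.3%.

The readings come from a simulation with made-up constants; noise was put on by code.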